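Two of us disagree about red. E turns G into X, and X then fades.

| flask | G | E | remark | time |
|---|---|---|---|---|
| Tuesday's | 49 mM | 9.8 µM | run made earlier |  |
| Wednesday's | 49 mM | 4.9 µM | run made earlier |  |
| Friday's | 49 mM | 20 µM | run made earlier |  |
| Thursday's | 74 mM | 9.8 µM | run made earlier |  |
| ochre | 49 mM | 9.8 µM | a single well-mixed tank run continuously and read at steady state, 40 min in it on average |  |
| teal | 49 mM | 9.8 µM | everything together in a closed stirred flask, run for 40 min | 40 min |
| violet | 49 mM | 9.8 µM | a tube with plug flow, the mixed feed as stated, residence time 40 min | 40 min |
| red | 49 mM (fed, over 40.0 min) | 9.8 µM | a stirred flask in which G is dosed at a steady rate over 40.0 min without added volume, worked up at 40 min | 40 min |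

- Tuesday's (time / min: X / %, G / %): 4.00: 38.9, 50.3; 10.0: 58.9, 13.3; 20.0: 41.2, 4.3; 30.0: 26.9, 2.0; 40.0: 20.5, 1.8
- Wednesday's (time / min: X / %, G / %): 4.00: 19.7, 71.6; 10.0: 41.2, 40.4; 20.0: 45.6, 14.0; 30.0: 34.0, 6.3; 40.0: 24.1, 3.3
- Friday's (time / min: X / %, G / %): 4.00: 67.0, 17.8; 10.0: 59.4, 3.8; 20.0: 35.4, 1.6; 30.0: 24.2, 0.6; 40.0: 19.2, 1.1
- Thursday's (time / min: X / %, G / %): 3.00: 21.3, 70.0; 6.00: 39.0, 44.9; 12.0: 56.9, 13.6; 20.0: 46.0, 4.4; 40.0: 21.5, 0.7

(scatter of a reading: 0.5 percentage points)

- the stated concentrations are those of everything mixed, before any reaction; amounts are the same in each set-up
- the numbers in the tables scatter with a standard deviation of 0.5 percentage points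
- the feed brings no volume worth counting
- the earlier runs were made in a closed, stirred flask
- a reading or a percentage of X counts all its forms, free or not
- a reading of G is of its free form alone

* the set-up with the highest amount of X at the outlet or at the end, in percent of the G put in ("none" if the first two lie within 2 percentage points) (ochre / teal / violet / red / none)
* amount of X at the outlet or at the end, in percent of the G put in, ochre
* amount of X at the outlet or at the end, in percent of the G put in, teal
* amount of X at the outlet or at the end, in percent of the G put in, violet
* amount of X at the outlet or at the end, in percent of the G put in, red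

The first says the vessel is of no account. Red, teal and violet hold the same E and the same G for the same 40 min. Between Wednesday's flask and Friday's, E went from 4.9 µM to 20 µM, yet X at 40.0 min moved just from 24.1 % to 19.2 %. So the first expects red near Tuesday's 20.5 %.

The second looks at the shape of Tuesday's curve. X climbs to a reading of 58.9 % at 10.0 min, then falls away. In teal and violet, every parcel of G has the same age at the end, so they sit at the tail of that curve. Red takes its G evenly over 40.0 min. Its ages therefore run evenly from zero to 40.0 min, which is its residence-time distribution, with a mean of 20.0 min.

Tuesday's reading at that age is 41.2 %. But the curve bends, so the second averages it over those ages, drawing straight lines between readings, and gets 36.2 %. This is the age mean, the batch curve averaged over the ages a flask holds. Using the reading at the mean age instead would cost 5 percentage points. The age mean assumes each parcel ages as in Tuesday's flask. The second reckons no number for ochre.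

The forecast sides with the second but prints a higher number than the second's: red 38.5 %, range 34 % to 43 %, since “dosing keeps G low”. It gives ochre 32 %, teal 20.5 % and violet 20.5 %, and names red as best.

The flask gives red 37.6 %, ochre 30.9 %, and teal and violet 20.4 % each, so red is best and the second wins. In red, [G] reached 5.59 mM at its highest, against 49 mM at the start of teal. The age mean falls 1.4 points short of red, while the reading at the mean age lies 3.6 points above it. Both stand above teal, so the single reading is the cheapest way to that ranking, and the average buys a closer number. The first's view has its region late: at 400 min, red gives 14.1 % and violet 14.1 %.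

    G + E → X + E, rate k1*[G]^2*[E]/(1 + ([G]/Kh1)^2) (11.0 mM, k = 83000 /M²/s)
    X ⇌ Z (K = 6.10, k = 0.0710 /min)
    G + X ⇌ J, settled at all times (K = 10.0 /M)

Violet read at 15 min holds one age, so its age mean is Tuesday's curve at that age, drawn straight between readings: 50.0 %. The computed value is 51.0 %.

Readings and results were generated by integration with made-up constants; the scatter is artificial.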